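**Retrosynthetic overview**

1. Rings A (quinone) and B (pyran) are made last and together: a 4-dienyl-4-hydroxycyclobutenone is ring-expanded thermally to a methoxyhydroquinone, oxidised, and closed by oxa-Michael addition of the tertiary alcohol across a cis olefin.
2. That cyclobutenone comes from methyl semisquarate (from dimethyl squarate) and a 1,3-dien-2-yllithium generated by a Shapiro reaction.
3. The Shapiro precursor comes from a cis-enedione (from 2,5-dimethylfuran) by enantioselective alkylzinc addition, which sets the chromene stereocentre and carries the cis geometry.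
4. The alkylzinc comes from a vinylcyclohexene, made by methylenation of the aldehyde from a catalytic asymmetric Diels–Alder reaction of methacrolein with (E)-3-methylpenta-1,3-diene.
5. Ring order: ring C first (with both of its stereocentres), then rings A and B in one operation.

Assumption: ring A = quinone ring, ring B = pyran ring, ring C = trimethylcyclohexene ring; the SMILES is read as (2S) at the chromene carbon and (1S,2R) in ring C (1-methyl and 2-methyl trans).

**Route**

Step 1
Reactants: 1 (E)-3-methylpenta-1,3-diene; 2 methacrolein (2-methylprop-2-enal)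
Product: 3 (1R,2S)-1,2,3-trimethylcyclohex-3-ene-1-carbaldehyde
Conditions: (R)-tetrahydro-1-(2-methylphenyl)-3,3-diphenyl-1H,3H-pyrrolo[1,2-c][1,3,2]oxazaborole (20 mol %), Tf2NH (17 mol %), 1 (3 equiv, Z isomer in commercial material is inert), CH2Cl2, −78 to −40 °C
Reagents that add atoms: none
Why: Enantioselective Diels–Alder reaction under Corey oxazaborolidinium catalysis: the methyl-bearing diene terminus bonds to C2 of the enal (1-substituent "ortho" control), the formyl group sits endo so CHO ends up cis to the new secondary methyl, and the (R)-catalyst is predicted by the formyl C–H···O model to shield the Re face at C2 of the s-trans-bound enal so the diene adds to the Si face, giving (1R,2S).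

Step 2
Reactants: 3 (1R,2S)-1,2,3-trimethylcyclohex-3-ene-1-carbaldehyde
Product: 4 (1S,2S)-1-ethenyl-1,2,3-trimethylcyclohex-3-ene
Conditions: Ph3PCH3Br, KOtBu, THF, 0 °C to rt
Reagents that add atoms: methyltriphenylphosphonium bromide, C[P+](c1ccccc1)(c1ccccc1)c1ccccc1.[Br-]
Why: Wittig methylenation of a non-enolisable aldehyde; no stereocentre is touched (the descriptor at C1 changes only through CIP priorities).

Step 3
Reactants: 5 2,5-dimethylfuran
Product: 6 (Z)-hex-3-ene-2,5-dione
Conditions: 3-chloroperoxybenzoic acid (1.0 equiv), CH2Cl2, 0 °C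
Reagents that add atoms: 3-chloroperoxybenzoic acid, OOC(=O)c1cccc(Cl)c1
Why: Peracid oxidative ring opening of a 2,5-dialkylfuran gives the enedione with the cis geometry fixed by the furan ring.

Step 4
Reactants: 4 (1S,2S)-1-ethenyl-1,2,3-trimethylcyclohex-3-ene; 6 (Z)-hex-3-ene-2,5-dione
Product: 9 (5S)-2,5-dimethyl-5-{2-[(1S,2R)-1,2,3-trimethylcyclohex-3-en-1-yl]ethyl}-2,5-dihydrofuran-2-ol, via alkyldiethylborane 7 (not isolated), via dialkylzinc 8 (not isolated)
Conditions: Et2BH (from BH3·SMe2 and Et3B), THF, 0 °C; Et2Zn, 0 °C, then vacuum; 6 (0.4 equiv), Ti(OiPr)4 (1.2 equiv per 6), N,N'-bis[(2-hydroxy-7,7-dimethylbicyclo[2.2.1]heptan-1-yl)methanesulfonyl]cyclohexane-1,2-diamine (10 mol %), toluene, 0 °C to rt; H2O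
Reagents that add atoms: none
Why: Anti-Markovnikov hydroboration of the terminal vinyl group, boron–zinc exchange (Knochel) and titanium bis(sulfonamide)-catalysed enantioselective 1,2-addition of the dialkylzinc to one ketone of the enedione (Walsh–Yus type) set the tertiary carbinol as (S), using the ligand antipode that delivers the alkyl group to the Si face of the carbonyl (O > alkenyl > CH3); the cis-γ-alkoxy enone then closes to the hemiketal, which masks the second ketone against over-addition.

Step 5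
Reactants: 9 (5S)-2,5-dimethyl-5-{2-[(1S,2R)-1,2,3-trimethylcyclohex-3-en-1-yl]ethyl}-2,5-dihydrofuran-2-ol
Product: 10 N'-[(3Z,5S)-5-hydroxy-5-methyl-7-[(1S,2R)-1,2,3-trimethylcyclohex-3-en-1-yl]hept-3-en-2-ylidene]-2,4,6-tri(propan-2-yl)benzenesulfonohydrazide
Conditions: 2,4,6-tri(propan-2-yl)benzenesulfonohydrazide (1.05 equiv), THF, 4 Å molecular sieves, rt
Reagents that add atoms: 2,4,6-tri(propan-2-yl)benzenesulfonohydrazide, CC(C)c1cc(C(C)C)c(S(=O)(=O)NN)c(C(C)C)c1
Why: Hydrazone formation through the ring-opened keto tautomer of the hemiketal under acid-free conditions; the carbinol and the cis olefin are not involved.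

Step 6
Reactants: 11 dimethyl squarate (3,4-dimethoxycyclobut-3-ene-1,2-dione)
Product: 13 methyl semisquarate (3-methoxycyclobut-3-ene-1,2-dione), via hydroxycyclobutenone 12 (not isolated)
Conditions: LiAlH(OtBu)3, THF, −78 °C; then 6 M aq HCl, CH2Cl2, 0 °C
Reagents that add atoms: water, O
Why: Selective 1,2-reduction of one vinylogous ester carbonyl, then acid-induced allylic transposition with loss of methanol (Liebeskind semisquarate synthesis); no stereocentre.

Step 7
Reactants: 10 N'-[(3Z,5S)-5-hydroxy-5-methyl-7-[(1S,2R)-1,2,3-trimethylcyclohex-3-en-1-yl]hept-3-en-2-ylidene]-2,4,6-tri(propan-2-yl)benzenesulfonohydrazide; 13 methyl semisquarate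
Product: 15 4-hydroxy-4-[(3Z,5S)-5-hydroxy-5-methyl-7-[(1S,2R)-1,2,3-trimethylcyclohex-3-en-1-yl]hepta-1,3-dien-2-yl]-3-methoxycyclobut-2-en-1-one, via dienyllithium 14 (not isolated)
Conditions: n-BuLi (3.2 equiv), TMEDA, THF, −78 to 0 °C; then 13, −78 °C; AcOH
Reagents that add atoms: none
Why: Shapiro reaction (deprotonation at the only α-methyl, loss of sulfinate and N2) gives the 1,3-dien-2-yllithium, which adds 1,2 to the more electrophilic ketone of 13 (the carbonyl next to C–OMe, the other being a vinylogous ester); the existing stereocentres and the cis olefin are spectators, and the new ring carbinol (epimer mixture) is destroyed in step 8.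

Step 8
Reactants: 15 4-hydroxy-4-[(3Z,5S)-5-hydroxy-5-methyl-7-[(1S,2R)-1,2,3-trimethylcyclohex-3-en-1-yl]hepta-1,3-dien-2-yl]-3-methoxycyclobut-2-en-1-one
Product: 19 (2S)-6-methoxy-2-methyl-2-{2-[(1S,2R)-1,2,3-trimethylcyclohex-3-en-1-yl]ethyl}-2H-chromene-5,8-dione, via hydroquinone 16 (not isolated), via alkenylquinone 17 (not isolated), via chromenediol 18 (not isolated)
Conditions: toluene, K2CO3, 110 °C, 1 h; then Ag2O (3 equiv), rt
Reagents that add atoms: none
Why: Proposed new method: thermal 4π ring opening of the 4-alkenyl-4-hydroxycyclobutenone to a dienylketene and 6π closure (Liebeskind–Moore ring expansion) builds ring A as the hydroquinone with OMe next to the carbinol-derived carbon; Ag2O gives the quinone, the cis-held tertiary hydroxyl adds to the free quinone carbon β to the more electrophilic carbonyl (intramolecular oxa-Michael) and the chromenediol is reoxidised, so rings A and B form in one flask with no bond to the chromene stereocentre broken; the closest known reactions are the Liebeskind–Moore hydroquinone synthesis and oxidative addition of alcohols to quinones.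

**Compound list**

1 | (E)-3-methylpenta-1,3-diene | C=C/C(C)=C/C | starting material
2 | methacrolein (2-methylprop-2-enal) | CC(=C)C=O | starting material
3 | (1R,2S)-1,2,3-trimethylcyclohex-3-ene-1-carbaldehyde (CHO cis to the 2-methyl) | O=C[C@]1(C)CCC=C(C)[C@@H]1C | intermediate
4 | (1S,2S)-1-ethenyl-1,2,3-trimethylcyclohex-3-ene | C=C[C@]1(C)CCC=C(C)[C@@H]1C | intermediate
5 | 2,5-dimethylfuran | Cc1ccc(C)o1 | starting material
6 | (Z)-hex-3-ene-2,5-dione | CC(=O)/C=C\C(C)=O | intermediate
7 | diethyl{2-[(1R,2R)-1,2,3-trimethylcyclohex-3-en-1-yl]ethyl}borane (not isolated; same spatial arrangement as 4) | CCB(CC)CC[C@]1(C)CCC=C(C)[C@@H]1C | intermediate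
8 | bis{2-[(1S,2R)-1,2,3-trimethylcyclohex-3-en-1-yl]ethyl}zinc (not isolated) | [Zn](CC[C@]1(C)CCC=C(C)[C@@H]1C)CC[C@]2(C)CCC=C(C)[C@@H]2C | intermediate
9 | (5S)-2,5-dimethyl-5-{2-[(1S,2R)-1,2,3-trimethylcyclohex-3-en-1-yl]ethyl}-2,5-dihydrofuran-2-ol (both epimers at C2) | CC1(O)C=C[C@](C)(CC[C@]2(C)CCC=C(C)[C@@H]2C)O1 | intermediate
10 | N'-[(3Z,5S)-5-hydroxy-5-methyl-7-[(1S,2R)-1,2,3-trimethylcyclohex-3-en-1-yl]hept-3-en-2-ylidene]-2,4,6-tri(propan-2-yl)benzenesulfonohydrazide | CC(=NNS(=O)(=O)c1c(C(C)C)cc(C(C)C)cc1C(C)C)/C=C\[C@](C)(CC[C@]2(C)CCC=C(C)[C@@H]2C)O | intermediate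
11 | dimethyl squarate (3,4-dimethoxycyclobut-3-ene-1,2-dione) | COC1=C(OC)C(=O)C1=O | starting material
12 | 4-hydroxy-2,3-dimethoxycyclobut-2-en-1-one (not isolated) | COC1=C(OC)C(O)C1=O | intermediate
13 | methyl semisquarate (3-methoxycyclobut-3-ene-1,2-dione) | COC1=CC(=O)C1=O | intermediate
14 | lithium (3Z,5S)-2-lithio-5-methyl-7-[(1S,2R)-1,2,3-trimethylcyclohex-3-en-1-yl]hepta-1,3-dien-5-olate (not isolated) | [Li]C(=C)/C=C\[C@](C)(CC[C@]1(C)CCC=C(C)[C@@H]1C)O[Li] | intermediate
15 | 4-hydroxy-4-[(3Z,5S)-5-hydroxy-5-methyl-7-[(1S,2R)-1,2,3-trimethylcyclohex-3-en-1-yl]hepta-1,3-dien-2-yl]-3-methoxycyclobut-2-en-1-one (both epimers at the ring carbinol) | COC1=CC(=O)C1(O)C(=C)/C=C\[C@](C)(CC[C@]2(C)CCC=C(C)[C@@H]2C)O | intermediate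
16 | 2-[(1Z,3S)-3-hydroxy-3-methyl-5-[(1S,2R)-1,2,3-trimethylcyclohex-3-en-1-yl]pent-1-en-1-yl]-6-methoxybenzene-1,4-diol (not isolated) | COc1cc(O)cc(/C=C\[C@](C)(CC[C@]2(C)CCC=C(C)[C@@H]2C)O)c1O | intermediate
17 | 2-[(1Z,3S)-3-hydroxy-3-methyl-5-[(1S,2R)-1,2,3-trimethylcyclohex-3-en-1-yl]pent-1-en-1-yl]-6-methoxycyclohexa-2,5-diene-1,4-dione (not isolated) | COC1=CC(=O)C=C(/C=C\[C@](C)(CC[C@]2(C)CCC=C(C)[C@@H]2C)O)C1=O | intermediate
18 | (2S)-6-methoxy-2-methyl-2-{2-[(1S,2R)-1,2,3-trimethylcyclohex-3-en-1-yl]ethyl}-2H-chromene-5,8-diol (not isolated) | COc1cc(O)c2c(C=C[C@](C)(CC[C@]3(C)CCC=C(C)[C@@H]3C)O2)c1O | intermediate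
19 | (2S)-6-methoxy-2-methyl-2-{2-[(1S,2R)-1,2,3-trimethylcyclohex-3-en-1-yl]ethyl}-2H-chromene-5,8-dione | COC1=CC(=O)C2=C(C=C[C@](C)(CC[C@]3(C)CCC=C(C)[C@@H]3C)O2)C1=O | target

**Step count and risk**

Total step count: 8. Longest linear sequence: 6 (steps 1, 2, 4, 5, 7, 8).

The three steps most likely to fail are steps 4, 7 and 8.

Step 4 is risky because the cis-enedione may isomerise, add twice, or undergo conjugate addition under the titanium conditions, and because cis-enones are untested with this catalyst class. The fallback sets out from 6 (with dialkylzinc 8) and returns at 9; it separates the geometry problem from the addition. Compound 6 is isomerised (cat. I2, CH2Cl2, rt) to (E)-hex-3-ene-2,5-dione F1, and 8 is added to it with the same titanium catalyst, for which trans-enones are the established substrates. This gives (3E,5S)-5-hydroxy-5-methyl-7-[(1S,2R)-1,2,3-trimethylcyclohex-3-en-1-yl]hept-3-en-2-one F2. F2 is then isomerised photochemically (365 nm, thioxanthone, MeCN); the cis isomer is drained from the photostationary mixture as the hemiketal 9.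

Step 7 is risky because the Shapiro step must tolerate a free tertiary alkoxide, and the dienyllithium may be unstable or add poorly. The fallback sets out from 9 and returns at 15; it avoids the organolithium altogether. The keto tautomer of 9 is converted (KN(SiMe3)2, 2.2 equiv, then N-(5-chloropyridin-2-yl)-1,1,1-trifluoro-N-(trifluoromethylsulfonyl)methanesulfonamide, THF, −78 °C) into (3Z,5S)-5-hydroxy-5-methyl-7-[(1S,2R)-1,2,3-trimethylcyclohex-3-en-1-yl]hepta-1,3-dien-2-yl trifluoromethanesulfonate F3. F3 is coupled with 13 in a Nozaki–Hiyama–Kishi reaction (CrCl2, NiCl2 cat., DMF, rt) to give 15.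

Step 8 is risky for two reasons. At 110 °C the hydroquinone 16 may lose water between its ortho phenol and the allylic tertiary alcohol, giving a regioisomeric, racemised chromene. The tertiary alcohol may also add only sluggishly to quinone 17. The fallback sets out from dialkylzinc 8 (made from 4 as in step 4) and returns at 17. It takes ring A from an arene and closes only ring B at the end, at room temperature. It therefore answers the thermal failure but still relies on the oxa-Michael closure of 17.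

- Commercial 8-methoxycoumarin is opened with MeLi (1 equiv, THF, −78 °C) and the phenoxide is silylated (t-BuMe2SiCl) to give (Z)-4-[2-(tert-butyldimethylsilyloxy)-3-methoxyphenyl]but-3-en-2-one F4.
- Addition of 8 under the step 4 conditions gives (1Z,3S)-1-[2-(tert-butyldimethylsilyloxy)-3-methoxyphenyl]-3-methyl-5-[(1S,2R)-1,2,3-trimethylcyclohex-3-en-1-yl]pent-1-en-3-ol F5.
- Bu4NF gives 2-[(1Z,3S)-3-hydroxy-3-methyl-5-[(1S,2R)-1,2,3-trimethylcyclohex-3-en-1-yl]pent-1-en-1-yl]-6-methoxyphenol F6.
- Oxidation para to the hydroxyl with (KSO3)2NO (KH2PO4 buffer, acetone–water, 0 °C) gives quinone 17, which is closed and reoxidised to 19 with K2CO3 and Ag2O as in the second half of step 8.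

Further compounds
F1 | step 4 | (E)-hex-3-ene-2,5-dione | CC(=O)/C=C/C(C)=O
F2 | step 4 | (3E,5S)-5-hydroxy-5-methyl-7-[(1S,2R)-1,2,3-trimethylcyclohex-3-en-1-yl]hept-3-en-2-one | CC(=O)/C=C/[C@](C)(CC[C@]1(C)CCC=C(C)[C@@H]1C)O
F3 | step 7 | (3Z,5S)-5-hydroxy-5-methyl-7-[(1S,2R)-1,2,3-trimethylcyclohex-3-en-1-yl]hepta-1,3-dien-2-yl trifluoromethanesulfonate | C=C(OS(=O)(=O)C(F)(F)F)/C=C\[C@](C)(CC[C@]1(C)CCC=C(C)[C@@H]1C)O
F4 | step 8 | (Z)-4-[2-(tert-butyldimethylsilyloxy)-3-methoxyphenyl]but-3-en-2-one | CC(=O)/C=C\c1cccc(OC)c1O[Si](C)(C)C(C)(C)C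
F5 | step 8 | (1Z,3S)-1-[2-(tert-butyldimethylsilyloxy)-3-methoxyphenyl]-3-methyl-5-[(1S,2R)-1,2,3-trimethylcyclohex-3-en-1-yl]pent-1-en-3-ol | COc1cccc(/C=C\[C@](C)(CC[C@]2(C)CCC=C(C)[C@@H]2C)O)c1O[Si](C)(C)C(C)(C)C
F6 | step 8 | 2-[(1Z,3S)-3-hydroxy-3-methyl-5-[(1S,2R)-1,2,3-trimethylcyclohex-3-en-1-yl]pent-1-en-1-yl]-6-methoxyphenol | COc1cccc(/C=C\[C@](C)(CC[C@]2(C)CCC=C(C)[C@@H]2C)O)c1O
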